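Ring C is closed last, at the aryl ether bond O1–C8a. O1 links the stereogenic benzylic carbon C2 to the ring A carbon C8a, so a copper-catalysed intramolecular O-arylation of a preformed (S)-carbinol builds the chroman in one operation without touching the C2–O bond or its configuration. The substrate is an (S)-1,3-diarylpropan-1-ol: ring B carries both prenyl groups and a MOM ether, ring A an ortho-bromide and a MOM ether, and C4 is held as a dioxolane so that no β-hydroxy ketone ever meets base. The dioxolane is installed before the stereocentre exists, and C2 is set by asymmetric transfer hydrogenation.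

Key step: step 8

Remark: flavanone numbering is used (O1, C2, C3, C4, C4a, C5 to C8, C8a; ring A is the benzo ring, ring C the oxygen heterocycle, ring B the 2-aryl group); the target SMILES defines C2 as (S); MOM stands for methoxymethyl.

Step 1
Reactants: 1 methyl 2-bromo-4-hydroxybenzoate
Product: 2 methyl 2-bromo-4-(methoxymethoxy)benzoate
Conditions: NaH, DMF, 0 °C; MOMCl, 0 °C to rt
Reagents that add atoms: chloromethyl methyl ether (MOMCl), COCCl
Why: Williamson-type O-alkylation of the sodium phenoxide by the reactive α-chloro ether should be fast and clean, and the resulting acetal tolerates every basic and organometallic step that follows.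

Step 2
Reactants: 2 methyl 2-bromo-4-(methoxymethoxy)benzoate; 3 N-methoxy-N-methylacetamide (2.1 equiv)
Product: 5 3-[2-bromo-4-(methoxymethoxy)phenyl]-N-methoxy-N-methyl-3-oxopropanamide, via lithium enolate of N-methoxy-N-methylacetamide 4 (not isolated)
Conditions: 3, LiN(iPr)2 (2.0 equiv), THF, −78 °C; then 2, −78 to −40 °C; AcOH quench
Reagents that add atoms: none
Why: Crossed Claisen condensation in which the aryl ester cannot enolise and the preformed amide enolate is the only nucleophile; the β-keto amide is deprotonated as it forms by the second equivalent of enolate, which should stop the sequence at mono-acylation, and no free amide base is left to attack the aryl bromide or the ring hydrogen between bromine and the MOM ether.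

Step 3
Reactants: 5 3-[2-bromo-4-(methoxymethoxy)phenyl]-N-methoxy-N-methyl-3-oxopropanamide
Product: 6 2-{2-[2-bromo-4-(methoxymethoxy)phenyl]-1,3-dioxolan-2-yl}-N-methoxy-N-methylacetamide
Conditions: (TMSOCH2)2 (3 equiv), TMSOTf (0.1 equiv), CH2Cl2, −78 to 0 °C; pyridine, aq. NaHCO3
Reagents that add atoms: 1,2-bis(trimethylsilyloxy)ethane, C[Si](C)(C)OCCO[Si](C)(C)C
Why: Silyl-transfer ketalisation under TMSOTf catalysis (Noyori conditions) is aprotic and runs cold, so the aryl MOM ether and the Weinreb amide should survive, and the ketone is masked at a stage where no acid-labile benzylic oxygen function exists yet.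

Step 4
Reactants: 7 4-bromophenol; 8 1-bromo-3-methylbut-2-ene (prenyl bromide, 2.2 equiv)
Product: 9 4-bromo-2,6-bis(3-methylbut-2-enyl)phenol
Conditions: NaH (2.2 equiv), toluene, 0 °C; 8, rt
Reagents that add atoms: none
Why: ortho-C-Alkylation of a sodium phenoxide in a non-polar solvent, where the tight ion pair shields oxygen and directs the allylic bromide to carbon with SN2 regiochemistry; bromine blocks the para position, so repeating the alkylation in the same flask should place the two linear prenyl groups at C2 and C6.

Step 5
Reactants: 9 4-bromo-2,6-bis(3-methylbut-2-enyl)phenol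
Product: 10 5-bromo-2-(methoxymethoxy)-1,3-bis(3-methylbut-2-enyl)benzene
Conditions: NaH, DMF, 0 °C; MOMCl, rt
Reagents that add atoms: chloromethyl methyl ether (MOMCl), COCCl
Why: Williamson-type O-alkylation, in which the unsolvated phenoxide of the hindered 2,6-dialkylphenol in DMF should still reach the small and very reactive α-chloro ether.

Step 6
Reactants: 10 5-bromo-2-(methoxymethoxy)-1,3-bis(3-methylbut-2-enyl)benzene (1.3 equiv); 6 2-{2-[2-bromo-4-(methoxymethoxy)phenyl]-1,3-dioxolan-2-yl}-N-methoxy-N-methylacetamide
Product: 12 2-{2-[2-bromo-4-(methoxymethoxy)phenyl]-1,3-dioxolan-2-yl}-1-[4-(methoxymethoxy)-3,5-bis(3-methylbut-2-enyl)phenyl]ethanone, via aryl Grignard reagent 11 (not isolated)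
Conditions: 10, Mg turnings (I2 activation), THF, 50 °C; then 6, 0 °C to rt; aq. NH4Cl
Reagents that add atoms: none
Why: Grignard formation by magnesium insertion followed by Weinreb ketone synthesis, in which the five-membered magnesium chelate of the tetrahedral adduct should hold until work-up and so prevent over-addition, while an arylmagnesium bromide neither exchanges with the ring A bromide nor opens the dioxolane at 0 °C.

Step 7
Reactants: 12 2-{2-[2-bromo-4-(methoxymethoxy)phenyl]-1,3-dioxolan-2-yl}-1-[4-(methoxymethoxy)-3,5-bis(3-methylbut-2-enyl)phenyl]ethanone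
Product: 13 (S)-2-{2-[2-bromo-4-(methoxymethoxy)phenyl]-1,3-dioxolan-2-yl}-1-[4-(methoxymethoxy)-3,5-bis(3-methylbut-2-enyl)phenyl]ethanol
Conditions: RuCl(p-cymene)[(S,S)-TsDPEN] (2 mol %), HCO2H/Et3N (1:1), DMF, 40 °C
Reagents that add atoms: none
Why: Noyori asymmetric transfer hydrogenation sets C2: the (S,S)-TsDPEN ruthenium hydride recognises the aryl group through its CH–π contact with the cymene ligand and, as for acetophenone-type ketones, should deliver hydride to the face that gives the (S)-carbinol, while the amine-rich formate medium leaves the ketal, the MOM ethers, the prenyl alkenes and the aryl bromide untouched.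

Step 8
Reactants: 13 (S)-2-{2-[2-bromo-4-(methoxymethoxy)phenyl]-1,3-dioxolan-2-yl}-1-[4-(methoxymethoxy)-3,5-bis(3-methylbut-2-enyl)phenyl]ethanol
Product: 14 (S)-7-(methoxymethoxy)-2-[4-(methoxymethoxy)-3,5-bis(3-methylbut-2-enyl)phenyl]spiro[chromane-4,2'-[1,3]dioxolane]
Conditions: CuI (10 mol %), 3,4,7,8-tetramethyl-1,10-phenanthroline (20 mol %), Cs2CO3 (2 equiv), toluene (0.05 M), 110 °C, argon
Reagents that add atoms: none
Why: Cs2CO3 deprotonates the carbinol and the alkoxide binds monovalent copper held by the phenanthroline ligand; the tethered aryl bromide then adds oxidatively to give an aryl(alkoxo) trivalent copper species in a seven-membered metallacycle, and C–O reductive elimination releases the aryl ether and returns monovalent copper. The closest known reaction type is the ligand-accelerated Ullmann O-arylation of aliphatic alcohols with aryl halides, whose intramolecular form is an established entry to chromans and dihydrobenzofurans. Ring C closes as a six-membered ring by bond formation between O1 and the aromatic carbon C8a, which joins O1, C2, C3, C4, C4a and C8a without any bond to C2 being made or broken. No stereocentre is created, and the (S) configuration at C2 is carried through because only the O–H and C8a–Br bonds react. The step needs ring closure to outrun intermolecular etherification and protodebromination, which moderate dilution and the favourable six-membered closure should secure. The dioxolane at C4 removes the acidic C3 hydrogens of a β-hydroxy ketone, so retro-aldol cleavage and dehydration to a chalcone are closed off, and it also keeps the product from the base-induced ring opening by which flavanones racemise.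

Step 9
Reactants: 14 (S)-7-(methoxymethoxy)-2-[4-(methoxymethoxy)-3,5-bis(3-methylbut-2-enyl)phenyl]spiro[chromane-4,2'-[1,3]dioxolane]
Product: 15 (2S)-7-hydroxy-2-[4-hydroxy-3,5-bis(3-methylbut-2-enyl)phenyl]chroman-4-one
Conditions: 3 M aq. HCl, MeOH, 40 °C
Reagents that add atoms: water, O
Why: Acid-catalysed acetal cleavage, in which the electron-rich aryl dioxolane should hydrolyse first to the C4 ketone and both MOM ethers are then transferred to methanol as dimethoxymethane; because acid, unlike base, does not open the flavanone by β-elimination of the O1 phenoxide, the (S) configuration at C2 should persist at moderate temperature.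

Compound list
1 | methyl 2-bromo-4-hydroxybenzoate | COC(=O)c1ccc(O)cc1Br | starting material
2 | methyl 2-bromo-4-(methoxymethoxy)benzoate | COCOc1ccc(C(=O)OC)c(Br)c1 | intermediate
3 | N-methoxy-N-methylacetamide | CC(=O)N(C)OC | starting material
4 | lithium enolate of N-methoxy-N-methylacetamide (not isolated) | C=C(O[Li])N(C)OC | intermediate
5 | 3-[2-bromo-4-(methoxymethoxy)phenyl]-N-methoxy-N-methyl-3-oxopropanamide | COCOc1ccc(C(=O)CC(=O)N(C)OC)c(Br)c1 | intermediate
6 | 2-{2-[2-bromo-4-(methoxymethoxy)phenyl]-1,3-dioxolan-2-yl}-N-methoxy-N-methylacetamide | COCOc1ccc(C2(CC(=O)N(C)OC)OCCO2)c(Br)c1 | intermediate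
7 | 4-bromophenol | Oc1ccc(Br)cc1 | starting material
8 | 1-bromo-3-methylbut-2-ene (prenyl bromide) | CC(C)=CCBr | starting material
9 | 4-bromo-2,6-bis(3-methylbut-2-enyl)phenol | CC(C)=CCc1cc(Br)cc(CC=C(C)C)c1O | intermediate
10 | 5-bromo-2-(methoxymethoxy)-1,3-bis(3-methylbut-2-enyl)benzene | CC(C)=CCc1cc(Br)cc(CC=C(C)C)c1OCOC | intermediate
11 | [4-(methoxymethoxy)-3,5-bis(3-methylbut-2-enyl)phenyl]magnesium bromide (aryl Grignard reagent, not isolated) | CC(C)=CCc1cc([Mg]Br)cc(CC=C(C)C)c1OCOC | intermediate
12 | 2-{2-[2-bromo-4-(methoxymethoxy)phenyl]-1,3-dioxolan-2-yl}-1-[4-(methoxymethoxy)-3,5-bis(3-methylbut-2-enyl)phenyl]ethanone | CC(C)=CCc1cc(C(=O)CC2(c3ccc(OCOC)cc3Br)OCCO2)cc(CC=C(C)C)c1OCOC | intermediate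
13 | (S)-2-{2-[2-bromo-4-(methoxymethoxy)phenyl]-1,3-dioxolan-2-yl}-1-[4-(methoxymethoxy)-3,5-bis(3-methylbut-2-enyl)phenyl]ethanol | CC(C)=CCc1cc([C@@H](O)CC2(c3ccc(OCOC)cc3Br)OCCO2)cc(CC=C(C)C)c1OCOC | intermediate
14 | (S)-7-(methoxymethoxy)-2-[4-(methoxymethoxy)-3,5-bis(3-methylbut-2-enyl)phenyl]spiro[chromane-4,2'-[1,3]dioxolane] | CC(C)=CCc1cc([C@@H]2CC3(OCCO3)c3ccc(OCOC)cc3O2)cc(CC=C(C)C)c1OCOC | intermediate
15 | (2S)-7-hydroxy-2-[4-hydroxy-3,5-bis(3-methylbut-2-enyl)phenyl]chroman-4-one | CC(C)=CCc1cc([C@@H]2CC(=O)c3ccc(O)cc3O2)cc(CC=C(C)C)c1O | target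

Total step count: 9. Longest linear sequence: 7 steps (steps 1, 2, 3, 6, 7, 8 and 9).

Steps most likely to fail

1. Step 8. Oxidative addition at the bromide flanked by the quaternary ketal carbon may be slow, so that protodebromination or intermolecular etherification overtakes ring closure. The fallback forms O1–C2 instead of O1–C8a and sets out from ketone 12. Transfer hydrogenation with the enantiomeric catalyst RuCl(p-cymene)[(R,R)-TsDPEN] should give the (R)-bromo alcohol F1. Miyaura borylation (B2pin2, PdCl2(dppf), KOAc, dioxane, 80 °C) would convert it into the (R)-aryl pinacol boronate F2, and oxidation with NaBO3·4H2O in THF–water into the (R)-hydroxy phenol F3. Mitsunobu cyclisation (PPh3, DIAD, THF, 0 °C) should then displace the activated carbinol oxygen by the ring A phenol with inversion, which returns to the route at 14 with the (S) configuration.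

2. Step 3. The aryl MOM ether may be lost to the silyl triflate, or the reaction may stall because the β-keto amide is silylated at oxygen instead of being ketalised. The fallback sets out from 5 and uses thermodynamic, azeotropic ketalisation (ethylene glycol, TsOH, benzene, reflux with water removal). This accepts cleavage of the MOM ether and should give the free-phenol dioxolane amide F4. Re-protection (NaH, MOMCl, DMF) comes back to the route at 6.

3. Step 4. O-alkylation and incomplete or excessive alkylation compete with the double ortho-C-alkylation, so the 2,6-dialkylated phenol may be obtained only in low amount from a mixture. The fallback sets out from 7 and fixes both positions by halogen. Double ortho-iodination (N-iodosuccinimide, cat. TsOH, MeCN) should give 4-bromo-2,6-diiodophenol F5, and MOM protection (NaH, MOMCl, DMF) its ether 5-bromo-1,3-diiodo-2-(methoxymethoxy)benzene F6. A twofold Stille coupling with tributyl(3-methylbut-2-enyl)stannane (Pd(PPh3)4, DMF, 80 °C), selective for the two carbon–iodine bonds over the carbon–bromine bond, should deliver the linear prenyl groups and rejoin the route at 10.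

Further compounds
F1 | step 8 | (R)-2-{2-[2-bromo-4-(methoxymethoxy)phenyl]-1,3-dioxolan-2-yl}-1-[4-(methoxymethoxy)-3,5-bis(3-methylbut-2-enyl)phenyl]ethanol | CC(C)=CCc1cc([C@H](O)CC2(c3ccc(OCOC)cc3Br)OCCO2)cc(CC=C(C)C)c1OCOC
F2 | step 8 | (R)-1-[4-(methoxymethoxy)-3,5-bis(3-methylbut-2-enyl)phenyl]-2-{2-[4-(methoxymethoxy)-2-(4,4,5,5-tetramethyl-1,3,2-dioxaborolan-2-yl)phenyl]-1,3-dioxolan-2-yl}ethanol | CC(C)=CCc1cc([C@H](O)CC2(c3ccc(OCOC)cc3B3OC(C)(C)C(C)(C)O3)OCCO2)cc(CC=C(C)C)c1OCOC
F3 | step 8 | (R)-2-{2-[2-hydroxy-4-(methoxymethoxy)phenyl]-1,3-dioxolan-2-yl}-1-[4-(methoxymethoxy)-3,5-bis(3-methylbut-2-enyl)phenyl]ethanol | CC(C)=CCc1cc([C@H](O)CC2(c3ccc(OCOC)cc3O)OCCO2)cc(CC=C(C)C)c1OCOC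
F4 | step 3 | 2-[2-(2-bromo-4-hydroxyphenyl)-1,3-dioxolan-2-yl]-N-methoxy-N-methylacetamide | CON(C)C(=O)CC1(c2ccc(O)cc2Br)OCCO1
F5 | step 4 | 4-bromo-2,6-diiodophenol | Oc1c(I)cc(Br)cc1I
F6 | step 4 | 5-bromo-1,3-diiodo-2-(methoxymethoxy)benzene | COCOc1c(I)cc(Br)cc1I
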